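## Retrosynthetic overview
1. The target comes from a bis-allylic alcohol by alcohol oxidation and O–Si cleavage. That alcohol is cut at C10–C11 into a 2-substituted acrolein and an (E)-alkenylzinc made from 3-methyl-3-(trimethylsilyloxy)but-1-yne.
2. The acrolein C10–O bond comes from the isopropenyl CH3 with SeO2 (ene reaction, then [2,3]-sigmatropic shift).
3. The key bond is C6–O(tigloyl). It forms in the [3,3]-sigmatropic shift of an N-vinyl-O-tigloylhydroxylamine, made from the N-methyl nitrone of the cis-epoxy ketone and tigloyl chloride.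
4. The cis-epoxy ketone comes from hydroxyl-directed epoxidation of (−)-cis-carveol, which comes from (R)-(−)-carvone. The carvone C5 centre relays C1, then C2/C3, then C6.
5. Rings: the carbocycle is bought with carvone. The oxirane is the only ring made (step 2).

Assumption: atoms carry carvone numbers (C1 carbonyl, C2 methyl-bearing, C3, C4, C5 side-chain-bearing, C6; C8/C9/C10 = isopropenyl C, =CH2, CH3; C11–C13 = added chain), and 1, 6, 15 and MeNHOH·HCl are bought.

## Route

Step 1
Reactants: 1 (R)-(−)-carvone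
Product: 2 (1R,5R)-2-methyl-5-(prop-1-en-2-yl)cyclohex-2-en-1-ol ((−)-cis-carveol; OH cis to isopropenyl)
Conditions: NaBH4, CeCl3·7H2O, MeOH, −20 °C
Reagents that add atoms: none
Why: Luche 1,2-reduction; axial hydride delivery to the half-chair with an equatorial isopropenyl group gives the equatorial C1–OH, cis to the C5 substituent (1R).

Step 2
Reactants: 2 (−)-cis-carveol
Product: 3 (1R,2R,4S,6S)-1-methyl-4-(prop-1-en-2-yl)-7-oxabicyclo[4.1.0]heptan-2-ol (OH, epoxide O and isopropenyl all on one face)
Conditions: VO(acac)2 (2 mol %), t-BuOOH (decane), CH2Cl2, 0 °C → rt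
Reagents that add atoms: tert-butyl hydroperoxide, CC(C)(C)OO
Why: Hydroxyl-directed vanadium-catalysed epoxidation; the vanadium alkoxide at C1 delivers oxygen to C2=C3 on its own face, which sets C2 and C3 cis to the isopropenyl group and leaves the undirected 1,1-disubstituted alkene alone.

Step 3
Reactants: 3 epoxy alcohol
Product: 4 (1S,4R,6S)-1-methyl-4-(prop-1-en-2-yl)-7-oxabicyclo[4.1.0]heptan-2-one (cis-carvone epoxide)
Conditions: Dess–Martin periodinane, pyridine, CH2Cl2, 0 °C → rt
Reagents that add atoms: none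
Why: Dess–Martin oxidation under buffered conditions; no stereocentre is epimerisable, and the product is the epoxide diastereomer that direct alkaline H2O2 epoxidation of carvone does not give.

Step 4
Reactants: 4 cis-carvone epoxide
Product: 5 (Z)-N-[(1R,4S,6S)-1-methyl-4-(prop-1-en-2-yl)-7-oxabicyclo[4.1.0]heptan-2-ylidene]methanamine N-oxide (N-methyl nitrone of 4; ring centres unchanged in space; N-methyl on the C6 side)
Conditions: MeNHOH·HCl, NaOAc, 3 Å MS, EtOH, rt → 40 °C
Reagents that add atoms: N-methylhydroxylamine hydrochloride, CNO.Cl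
Why: Nitrone formation by condensation of the ketone with an N-alkylhydroxylamine; acetate buffering spares the epoxide, the low temperature avoids nitrone–alkene cycloaddition, and the smaller O− takes the quaternary C2 side.

Step 5 (key step)
Reactants: 5 N-methyl nitrone; 6 tigloyl chloride ((E)-2-methylbut-2-enoyl chloride)
Product: 10 (1S,3S,4S,6S)-1-methyl-2-oxo-4-(prop-1-en-2-yl)-7-oxabicyclo[4.1.0]heptan-3-yl (E)-2-methylbut-2-enoate, via N-tigloyloxyiminium chloride 7 (not isolated), via N-vinyl-O-tigloylhydroxylamine 8 (not isolated), via 6-tigloyloxy N-methylimine 9 (not isolated)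
Conditions: 6, CH2Cl2, −78 °C; then Et3N, −78 → 0 °C; then AcOH/NaOAc buffer (pH 4.5), THF–H2O, rt
Reagents that add atoms: water, O
Why: Acylation–rearrangement of a nitrone: O-acylation before base is added (so no vinylketene forms from 6) and deprotonation at C6, the only α-CH, give 8, whose [3,3]-sigmatropic shift breaks the weak N–O bond and places the acyl oxygen on C6 opposite the C5 isopropenyl group and the epoxide oxygen, giving the trans-diequatorial (also thermodynamic) 6S ester after imine hydrolysis.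

Step 6
Reactants: 10 tigloyloxy epoxy ketone
Product: 14 (1S,3S,4S,6S)-1-methyl-2-oxo-4-(3-oxoprop-1-en-2-yl)-7-oxabicyclo[4.1.0]heptan-3-yl (E)-2-methylbut-2-enoate, via allylseleninic acid 11 (not isolated), via allyloxy(hydroxy)selane 12 (not isolated), via primary allylic alcohol 13 (not isolated)
Conditions: SeO2 (0.5 equiv), t-BuOOH (4 equiv, decane), CH2Cl2, rt → 35 °C
Reagents that add atoms: selenium dioxide, O=[Se]=O (passes on the oxygen); tert-butyl hydroperoxide, CC(C)(C)OO (restores the SeO2)
Why: SeO2 allylic oxidation: an ene reaction at the only electron-rich alkene gives 11, its [2,3]-sigmatropic shift forms the C10–O bond and restores the exocyclic methylene, and 13 is oxidised on to the enal in the same flask; the electron-poor tiglate alkene and all stereocentres stay untouched.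

Step 7
Reactants: 14 enal; 15 3-methyl-3-(trimethylsilyloxy)but-1-yne
Product: 19 (1S,3S,4S,6S)-4-[(4E)-3-hydroxy-6-methyl-6-(trimethylsilyloxy)hepta-1,4-dien-2-yl]-1-methyl-2-oxo-7-oxabicyclo[4.1.0]heptan-3-yl (E)-2-methylbut-2-enoate (mixture of C10 carbinol epimers), via (E)-alkenylzirconocene chloride 16 (not isolated), via (E)-alkenyl(methyl)zinc 17 (not isolated), via methylzinc alkoxide 18 (not isolated)
Conditions: 15 (slight excess over Zr), Cp2Zr(H)Cl, CH2Cl2, rt; ZnMe2 (toluene), −65 °C; 14, 0 °C; pH 7 buffer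
Reagents that add atoms: none
Why: Hydrozirconation, zinc transmetalation and aldehyde addition: syn Zr–H addition to the terminal alkyne fixes the E alkene, and the mild alkenylzinc adds 1,2 to the aldehyde only, sparing the hindered ketone, ester and epoxide; the C10 centre is erased in step 8.

Step 8
Reactants: 19 bis-allylic alcohol
Product: 21 (1S,3S,4S,6S)-4-[(4E)-6-hydroxy-6-methyl-3-oxohepta-1,4-dien-2-yl]-1-methyl-2-oxo-7-oxabicyclo[4.1.0]heptan-3-yl (E)-2-methylbut-2-enoate (CNP0263368.1), via silyl-protected dienone 20 (not isolated)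
Conditions: Dess–Martin periodinane, pyridine, CH2Cl2, 0 °C; then crude, citric acid (cat.), MeOH, rt
Reagents that add atoms: none
Why: Dess–Martin oxidation gives the cross-conjugated dienone without enolising C6, and mild acid methanolysis removes the labile tertiary O–SiMe3 group once the acid-sensitive bis-allylic carbinol is gone; no stereocentre is formed or disturbed.

## Compound list
1 | (R)-(−)-carvone | C=C(C)[C@@H]1CC=C(C)C(=O)C1 | starting material
2 | (−)-cis-carveol (1R,5R) | C=C(C)[C@@H]1CC=C(C)[C@H](O)C1 | intermediate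
3 | (1R,2R,4S,6S)-epoxy alcohol | C=C(C)[C@@H]1C[C@@H]2O[C@]2(C)[C@H](O)C1 | intermediate
4 | cis-carvone epoxide (1S,4R,6S) | C=C(C)[C@@H]1C[C@@H]2O[C@]2(C)C(=O)C1 | intermediate
5 | (Z)-N-methyl nitrone of 4 | C=C(C)[C@@H]1C[C@@H]2O[C@]2(C)/C(=[N+](/C)[O-])C1 | intermediate
6 | tigloyl chloride | C/C=C(\C)C(=O)Cl | starting material
7 | N-tigloyloxyiminium chloride | C=C(C)[C@@H]1C[C@@H]2O[C@]2(C)/C(=[N+](/C)OC(=O)/C(C)=C/C)C1.[Cl-] | intermediate
8 | N-vinyl-O-tigloylhydroxylamine (C1=C6 enamine) | C=C(C)[C@@H]1C[C@@H]2O[C@]2(C)C(N(C)OC(=O)/C(C)=C/C)=C1 | intermediate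
9 | 6-tigloyloxy N-methylimine (C=N geometry not fixed) | C=C(C)[C@@H]1C[C@@H]2O[C@]2(C)C(=NC)[C@H]1OC(=O)/C(C)=C/C | intermediate
10 | trans-6-tigloyloxy cis-carvone epoxide (1S,3S,4S,6S) | C=C(C)[C@@H]1C[C@@H]2O[C@]2(C)C(=O)[C@H]1OC(=O)/C(C)=C/C | intermediate
11 | allylseleninic acid | C=C(C[Se](=O)O)[C@@H]1C[C@@H]2O[C@]2(C)C(=O)[C@H]1OC(=O)/C(C)=C/C | intermediate
12 | allyloxy(hydroxy)selane | C=C(CO[Se]O)[C@@H]1C[C@@H]2O[C@]2(C)C(=O)[C@H]1OC(=O)/C(C)=C/C | intermediate
13 | C10 primary allylic alcohol | C=C(CO)[C@@H]1C[C@@H]2O[C@]2(C)C(=O)[C@H]1OC(=O)/C(C)=C/C | intermediate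
14 | C10 enal | C=C(C=O)[C@@H]1C[C@@H]2O[C@]2(C)C(=O)[C@H]1OC(=O)/C(C)=C/C | intermediate
15 | 3-methyl-3-(trimethylsilyloxy)but-1-yne | C#CC(C)(C)O[Si](C)(C)C | starting material
16 | (E)-alkenylzirconocene chloride (Cp rings drawn sigma-bonded) | C[Si](C)(C)OC(C)(C)/C=C/[Zr](Cl)(C1C=CC=C1)C1C=CC=C1 | intermediate
17 | (E)-alkenyl(methyl)zinc | C[Zn]/C=C/C(C)(C)O[Si](C)(C)C | intermediate
18 | methylzinc alkoxide of 19 | C=C(C(O[Zn]C)/C=C/C(C)(C)O[Si](C)(C)C)[C@@H]1C[C@@H]2O[C@]2(C)C(=O)[C@H]1OC(=O)/C(C)=C/C | intermediate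
19 | bis-allylic alcohol, O-SiMe3 protected, C10 epimers | C=C(C(O)/C=C/C(C)(C)O[Si](C)(C)C)[C@@H]1C[C@@H]2O[C@]2(C)C(=O)[C@H]1OC(=O)/C(C)=C/C | intermediate
20 | silyl-protected dienone | C=C(C(=O)/C=C/C(C)(C)O[Si](C)(C)C)[C@@H]1C[C@@H]2O[C@]2(C)C(=O)[C@H]1OC(=O)/C(C)=C/C | intermediate
21 | CNP0263368.1 | C=C(C(=O)/C=C/C(C)(C)O)[C@@H]1C[C@@H]2O[C@]2(C)C(=O)[C@H]1OC(=O)/C(C)=C/C | target

## Step count and risks
Total steps: 8. Longest linear sequence: 8 (1 → 21).

**Step 5 (together with its feeder, step 4).** The ketone is flanked by a quaternary epoxide carbon, so nitrone formation and acylation may be slow. The chloride counter-ion of 7 could attack the epoxide, and the face selectivity at C6 may be incomplete. The fallback sets out from 4. The lithium enolate is made with LiN(SiMe3)2 (THF, −78 °C; only C6 can be deprotonated). It is hydroxylated with MoO5·pyridine·HMPA anti to the isopropenyl group to give trans-6-hydroxy cis-carvone epoxide F1. Esterification with 6 (pyridine, cat. DMAP, CH2Cl2, 0 °C) comes back to the route at 10.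

**Step 6.** The ene step could abstract the tertiary C5–H instead of a methyl hydrogen. The reaction may also stall at alcohol 13 or degrade the α-acyloxy ketone on long exposure. The fallback sets out from 10. Ene-type allylic chlorination with NaOCl/CeCl3·7H2O (CH2Cl2–H2O, 0 °C) gives the C10 allylic chloride F2. N-Methylmorpholine N-oxide (MeCN, cat. NaI, 40 °C) displaces the chloride and fragments to the aldehyde, which comes back to the route at 14.

**Step 7.** The ketone carries two electronegative α-substituents and may compete with the aldehyde. The zirconium and zinc Lewis acids may also open the epoxide. The fallback sets out from 14 and replaces nucleophilic addition by neutral acyl cross-coupling.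
- Pinnick oxidation (NaClO2, NaH2PO4, 2-methylbut-2-ene, t-BuOH–H2O) gives the 2-substituted acrylic acid F3.
- 1-Chloro-N,N,2-trimethylprop-1-en-1-amine (CH2Cl2, 0 °C) gives the acid chloride F4.
- Stille acylation (Pd2(dba)3, P(2-furyl)3, THF, rt) uses (E)-2-methyl-4-(tributylstannyl)but-3-en-2-ol F5, made from 2-methylbut-3-yn-2-ol with Bu3SnH and PdCl2(PPh3)2.
- The coupling gives the dienone with the free tertiary alcohol directly. It comes back to the route at 21, so step 8 is not needed.

## Further compounds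
F1 | step 5 | trans-6-hydroxy cis-carvone epoxide | C=C(C)[C@@H]1C[C@@H]2O[C@]2(C)C(=O)[C@H]1O
F2 | step 6 | C10 allylic chloride of 10 | C=C(CCl)[C@@H]1C[C@@H]2O[C@]2(C)C(=O)[C@H]1OC(=O)/C(C)=C/C
F3 | step 7 | C10 acrylic acid | C=C(C(=O)O)[C@@H]1C[C@@H]2O[C@]2(C)C(=O)[C@H]1OC(=O)/C(C)=C/C
F4 | step 7 | C10 acid chloride | C=C(C(=O)Cl)[C@@H]1C[C@@H]2O[C@]2(C)C(=O)[C@H]1OC(=O)/C(C)=C/C
F5 | step 7 | (E)-2-methyl-4-(tributylstannyl)but-3-en-2-ol | CCCC[Sn](CCCC)(CCCC)/C=C/C(C)(C)O
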